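**Retrosynthetic overview**
- The target comes from a quinone bis(dimethyl ketal) that already carries the full C15 chain. One acid hydrolysis removes all six O-methyl groups (two ketals, two vinylogous esters).
- That bisketal comes from 8-(tetramethoxy-methylphenyl)octanoic acid and nonanoic acid in a one-cell anodic sequence. The arene is first converted to the quinone bisketal. A mixed Kolbe (decarboxylative radical–radical) coupling then makes the C7–C8 bond of the pentadecyl chain (numbered from the ring), and both carboxyl groups leave as CO2.
- Enabling feature: the side chain is an unbranched, heteroatom-free (CH2)14CH3. C7 and C8 are therefore plain primary radical carbons, and seven CH2 groups separate the coupling site from ring carbon C6. The six-membered ring bears oxygen on C1, C2, C4 and C5 as two equivalent para pairs, so it can be parked as one single, non-aromatic bisketal at the final quinone oxidation level.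
- The aryl-octanoic acid comes from 1,2,4,5-tetramethoxybenzene by two directed ortho-lithiations (MeI, then 1,7-dibromoheptane) and a Grignard carboxylation.
- No ring is formed, because the only ring (the six-membered carbocycle) is bought with the starting arene. The target has no stereocentre.

Key step: step 4

Assumption: 1,2,4,5-tetramethoxybenzene is taken as a catalogue compound, and the target is treated as one compound irrespective of which of its two equivalent hydroxyquinone tautomers is drawn.

Step 1
Reactants: 1 1,2,4,5-tetramethoxybenzene
Product: 3 1,2,4,5-tetramethoxy-3-methylbenzene, via aryllithium 2 (not isolated)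
Conditions: n-BuLi (1.05 equiv), THF, 0 °C to rt; MeI, 0 °C to rt
Reagents that add atoms: iodomethane, CI
Why: Directed ortho-metalation removes the ring proton flanked by two methoxy groups and the aryllithium is methylated by SN2 on MeI, with about one equivalent of base limiting double methylation.

Step 2
Reactants: 3 1,2,4,5-tetramethoxy-3-methylbenzene; 4 1,7-dibromoheptane (4 equiv)
Product: 6 1-(7-bromoheptyl)-2,3,5,6-tetramethoxy-4-methylbenzene, via aryllithium 5 (not isolated)
Conditions: n-BuLi (1.05 equiv), TMEDA, THF, 0 °C to rt; cannulated into 4, THF/DMPU, −20 °C to rt
Reagents that add atoms: none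
Why: A second directed ortho-metalation takes the only remaining ring C–H (flanked by two OMe, so ring lithiation outruns lateral lithiation of the methyl group), and SN2 alkylation of a primary bromide follows, with excess dibromide and inverse addition suppressing twofold substitution.

Step 3
Reactants: 6 1-(7-bromoheptyl)-2,3,5,6-tetramethoxy-4-methylbenzene
Product: 8 8-(2,3,5,6-tetramethoxy-4-methylphenyl)octanoic acid, via Grignard reagent 7 (not isolated)
Conditions: Mg, I2 (cat.), THF, reflux; CO2 (g), −20 °C to rt; 1 M HCl
Reagents that add atoms: carbon dioxide, O=C=O
Why: Grignard formation and carboxylation, to both of which aryl methyl ethers are inert, install the carboxyl group that acts as the traceless activator in the key step.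

Step 4
Reactants: 8 8-(2,3,5,6-tetramethoxy-4-methylphenyl)octanoic acid; 9 nonanoic acid (10 equiv)
Product: 11 1,3,3,4,6,6-hexamethoxy-2-methyl-5-pentadecylcyclohexa-1,4-diene, via bisketal acid 10 (not isolated)
Conditions: undivided cell, Pt anode, Pt cathode, NaOMe (2 equiv), dry MeOH; (i) 15 mA cm⁻², 0 °C, 2.3 F mol⁻¹; (ii) add 9, 250 mA cm⁻², 30–40 °C, until the electrolyte turns alkaline
Reagents that add atoms: methanol, CO
Why: Proposed new method: the step merges, at one platinum anode and in one electrolyte, two anodic reactions that are each established on their own, the nuclear bis-methoxylation of 1,4-dimethoxyarenes to quinone bisketals and the mixed Kolbe coupling of two alkanoic acids, a merger not yet shown for an acid that carries an electron-rich arene. In stage (i) the hexasubstituted ring, the most easily oxidised group present, gives up two electrons in an ECEC sequence and takes up methoxide at two para OMe-bearing carbons to give 10, basic methanol favouring this nuclear attack over benzylic substitution, and both para pairs (C2/C5 or C3/C6 of the aryl group) give the same constitution because they are exchanged by the twofold axis through aryl C1 and C4. In stage (ii) the added excess of 9 brings the medium to partial neutralisation, the anode potential rises into the Kolbe region, the adsorbed carboxylates of 10 and 9 each lose one electron and CO2, and the ring-bearing heptyl radical and the octyl radical combine in the high radical concentration at the electrode to form the C7–C8 bond of the pentadecyl chain. The step needs radical coupling rather than further oxidation to cations (Hofer–Moest path), which is secured because both radical carbons are unbranched primary CH2 groups without α-heteroatom, and it needs the ring to survive, which is secured because 10 is no longer aromatic, each of its two C=C bonds lies between two inductively withdrawing ketal carbons, and seven CH2 groups hold the ring away from the carboxylate layer on platinum and make radical attack on the ring an eight-membered or larger closure. Cross- versus homo-coupling is only statistical, so the cheap acid 9 is used in large excess and its own hydrocarbon dimer is removed by filtration through silica. No ring is closed and no stereocentre is formed.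

Step 5
Reactants: 11 1,3,3,4,6,6-hexamethoxy-2-methyl-5-pentadecylcyclohexa-1,4-diene
Product: 13 2,5-dihydroxy-3-methyl-6-pentadecylcyclohexa-2,5-diene-1,4-dione, via dimethoxyquinone 12 (not isolated)
Conditions: 70% aq HClO4, conc. HCl, 1,4-dioxane, rt
Reagents that add atoms: water, O
Why: Acid-catalysed ketal hydrolysis unmasks both quinone carbonyls at once, and the two remaining methoxy groups, vinylogous esters on a fully substituted quinone, are then replaced by addition–elimination of water in the same strong acid, a hydrolysis known for 2,5-dimethoxy-3-alkyl-1,4-benzoquinones.

**Compound list**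
1 | 1,2,4,5-tetramethoxybenzene | COc1cc(OC)c(OC)cc1OC | starting material
2 | (2,3,5,6-tetramethoxyphenyl)lithium | [Li]c1c(OC)c(OC)cc(OC)c1OC | intermediate
3 | 1,2,4,5-tetramethoxy-3-methylbenzene | Cc1c(OC)c(OC)cc(OC)c1OC | intermediate
4 | 1,7-dibromoheptane | BrCCCCCCCBr | starting material
5 | (2,3,5,6-tetramethoxy-4-methylphenyl)lithium | [Li]c1c(OC)c(OC)c(C)c(OC)c1OC | intermediate
6 | 1-(7-bromoheptyl)-2,3,5,6-tetramethoxy-4-methylbenzene | BrCCCCCCCc1c(OC)c(OC)c(C)c(OC)c1OC | intermediate
7 | [7-(2,3,5,6-tetramethoxy-4-methylphenyl)heptyl]magnesium bromide | Br[Mg]CCCCCCCc1c(OC)c(OC)c(C)c(OC)c1OC | intermediate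
8 | 8-(2,3,5,6-tetramethoxy-4-methylphenyl)octanoic acid | OC(=O)CCCCCCCc1c(OC)c(OC)c(C)c(OC)c1OC | intermediate
9 | nonanoic acid | CCCCCCCCC(=O)O | starting material
10 | 8-(2,3,3,5,6,6-hexamethoxy-4-methylcyclohexa-1,4-dien-1-yl)octanoic acid | OC(=O)CCCCCCCC1=C(OC)C(OC)(OC)C(C)=C(OC)C1(OC)OC | intermediate
11 | 1,3,3,4,6,6-hexamethoxy-2-methyl-5-pentadecylcyclohexa-1,4-diene | CCCCCCCCCCCCCCCC1=C(OC)C(OC)(OC)C(C)=C(OC)C1(OC)OC | intermediate
12 | 2,5-dimethoxy-3-methyl-6-pentadecylcyclohexa-2,5-diene-1,4-dione | CCCCCCCCCCCCCCCC1=C(OC)C(=O)C(C)=C(OC)C1=O | intermediate
13 | 2,5-dihydroxy-3-methyl-6-pentadecylcyclohexa-2,5-diene-1,4-dione | CCCCCCCCCCCCCCCC1=C(O)C(=O)C(C)=C(O)C1=O | target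

Total step count: 5. Longest linear sequence: 5 steps (1 → 3 → 6 → 8 → 11 → 13).

**Steps most likely to fail**

1. Step 4 (proposed new method).
   - What may go wrong: in stage (i), benzylic methoxylation of the two ring alkyl groups may compete with nuclear attack. In stage (ii), further anodic oxidation of the ring enol ether bonds, electrode fouling or radical disproportionation may erode the coupling.
   - Fallback (known chemistry, same bond, polar instead of anodic): it sets out from 6. Copper-catalysed alkyl–alkyl cross-coupling with commercial octylmagnesium bromide (Li2CuCl4 cat., THF/NMP, 0 °C) should give 1,2,4,5-tetramethoxy-3-methyl-6-pentadecylbenzene F1. Oxidative demethylation of F1 with ceric ammonium nitrate (MeCN/H2O, 0 °C) should give the dimethoxyquinone. The route is rejoined at 12, which is carried through the second half of step 5.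

2. Step 2.
   - What may go wrong: SN2 attack by the doubly ortho-substituted aryllithium may be slow, so that elimination, twofold substitution of the dibromide and simple protonation take over.
   - Fallback (cross-coupling instead of carbanion alkylation): it sets out from 3. Bromination with NBS in MeCN should give 1-bromo-2,3,5,6-tetramethoxy-4-methylbenzene F2. Zinc insertion into commercial ethyl 8-bromooctanoate (Zn, I2 cat., DMA, 80 °C) should give (8-ethoxy-8-oxooctyl)zinc bromide F3. Negishi coupling of F2 with F3 (Pd(OAc)2/SPhos, THF/DMA) should give ethyl 8-(2,3,5,6-tetramethoxy-4-methylphenyl)octanoate F4. Saponification (LiOH, THF/H2O) rejoins the route at 8, bypassing 6 and step 3.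

3. Step 5.
   - What may go wrong: hydrolysis may stall after the first vinylogous ester has fallen, since the hydroxyquinone formed is a poorer acceptor. The long exposure to strong acid may also degrade the quinone.
   - Fallback (demethylation at the arene oxidation level instead of hydrolysis at the quinone level): it sets out from 12, obtained by stopping step 5 after ketal hydrolysis with dilute aqueous acid. Reduction with aqueous Na2S2O4 should give 2,5-dimethoxy-3-methyl-6-pentadecylbenzene-1,4-diol F5. BBr3 (CH2Cl2, −78 °C to rt) should give 3-methyl-6-pentadecylbenzene-1,2,4,5-tetrol F6. Autoxidation of F6 in air during aqueous work-up rejoins the route at 13.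

**Further compounds**
F1 | step 4 | 1,2,4,5-tetramethoxy-3-methyl-6-pentadecylbenzene | CCCCCCCCCCCCCCCc1c(OC)c(OC)c(C)c(OC)c1OC
F2 | step 2 | 1-bromo-2,3,5,6-tetramethoxy-4-methylbenzene | Brc1c(OC)c(OC)c(C)c(OC)c1OC
F3 | step 2 | (8-ethoxy-8-oxooctyl)zinc bromide | CCOC(=O)CCCCCCC[Zn]Br
F4 | step 2 | ethyl 8-(2,3,5,6-tetramethoxy-4-methylphenyl)octanoate | CCOC(=O)CCCCCCCc1c(OC)c(OC)c(C)c(OC)c1OC
F5 | step 5 | 2,5-dimethoxy-3-methyl-6-pentadecylbenzene-1,4-diol | CCCCCCCCCCCCCCCc1c(OC)c(O)c(C)c(OC)c1O
F6 | step 5 | 3-methyl-6-pentadecylbenzene-1,2,4,5-tetrol | CCCCCCCCCCCCCCCc1c(O)c(O)c(C)c(O)c1O
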